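**Remark on the chemistry (assumption):** the target is drawn as its C4-enol tautomer. Polyprenylated-acylphloroglucinol numbering is used for all bicyclic compounds and their precursors: C1 = prenyl bridgehead, C2/C4 = enolised 1,3-diketone, C3 = aroyl carbon, C5 = geranyl bridgehead, C6 = CH2, C7 = CH(prenyl), C8 = CMe2, C9 = bridging ketone. This numbering coincides with the IUPAC locants of bicyclo[3.3.1]non-3-ene-2,9-dione.

## Analysis of the target

The target is (1S,5S,7R)-3-(3,4-dihydroxybenzoyl)-5-geranyl-4-hydroxy-8,8-dimethyl-1,7-diprenylbicyclo[3.3.1]non-3-ene-2,9-dione. Ring A (C1–C2–C3–C4–C5–C9) holds the enolised 1,3-diketone C2/C4 with the aroyl group on C3. Ring B (C1–C8–C7–C6–C5–C9) is a cyclohexanone, and the two rings share the bridgeheads and the C9 carbonyl. There are three stereocentres, but only two independent elements: the bridgeheads C1 and C5 are tied cis, and the C7 prenyl group is exo (equatorial on the chair of ring B, on the side of C9). C1 (prenyl) is a quaternary carbon bonded to the quaternary C8, while C5 (geranyl) is bonded to the C6 methylene; the two bridgeheads carry different allyl groups, so any route that treats them alike gives constitutional mixtures. Sensitive groups are four trisubstituted olefins (acid-labile; the geranyl 2,3-olefin must stay E), the β-triketone enol and the catechol, which rule out late hydrogenation, strong acid and oxidants. The feature that invites the strategy is twofold: the oxygen pattern C2/C4/C9 of ring A is that of phloroglucinol, so ring A is a dearomatised arene in which C5 is the carbon alkylated twice; and C6–C7–C8 with the two C8 methyl groups and the C7 prenyl group is a complete lavandulyl unit whose carbinyl carbon C8 is bonded to C1. If C1 and C3 both carry hydrogen when ring B closes, C5 is only prochiral, and the single lavandulyl stereocentre C7 can choose between the two enol ether arms. One bond (C1–C8) then closes ring B, joins the bridgehead to the quaternary carbon and fixes C1 and C5 relative to C7.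

## Retrosynthetic reasoning

**29 ⇒ 28.** The catechol and the triketone enol are unmasked last, in one operation, from the bis-silyl ether/methyl enol ether 28. The most oxidation- and acid-prone groups therefore never meet a base-mediated C–C bond formation.

**28 ⇒ 26 + 5.** The C1–prenyl bond is cut. C1 of 26 is a bridgehead CH flanked by the C2 and C9 carbonyl groups, so it can be metalated and alkylated with bromide 5. The bicycle enforces retention, and O-alkylation would need a bridgehead olefin. The prenyl group is placed on C1 after ring closure because a substituent on C1 (but not on C3) before ring closure would make C5 a stereocentre and destroy the symmetry on which the key step rests.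

**26 ⇒ 21 + 24.** The C3–aroyl bond is cut. The vinylic C3–H of the vinylogous ester 21 is its kinetically most acidic position, so it is acylated first with acid chloride 24. The aroyl group then blocks C3 during the bridgehead metalation.

**21 ⇒ 19 (key disconnection).** The C1–C8 bond is cut, which opens ring B. The precursor 19 is a 4,4-disubstituted 3,5-dimethoxycyclohexa-2,5-dienone whose ring has a mirror plane through C2 and C5; its only stereocentre is C7. The forward reaction must generate a tertiary cation at C8 from the tertiary alcohol (through imidate 20), let it be trapped by one of the two diastereotopic enol ether α-carbons, and lose the methyl group of that arm. This forms the most hindered bond of ring B, makes C5 stereogenic and sets C1, all under control of C7.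

**19 ⇒ 17 + 18.** The C5–geranyl bond is cut. Forward, phenol 17 is dearomatised by C-allylation at its substituted para position with geraniol 18. The geranyl group comes in intact, so its E olefin is never constructed, and no geranyl/prenyl regiochemical question arises because C5 is the only para carbon.

**17 ⇒ 14 + 12.** The aryl–C6 bond is cut. The aryllithium 15 from silyl ether 14 opens the chiral oxetane 12 at its CH2 carbon. This attaches the lavandulyl chain and sets free the tertiary alcohol at C8 without a protecting group, giving 17 by way of 16.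

**12 ⇒ 10 ⇒ 8 ⇒ 7 ⇒ 4 + 5 ⇒ 1 + 2.** The oxetane comes from diol 10, which is the Markovnikov hydrate of (S)-lavandulol 8. Alcohol 8 is the reduction product of imide 7, whose stereocentre (the future C7) is set by auxiliary-controlled deconjugative alkylation of imide 4 with bromide 5; imide 4 is made from auxiliary 1 and acid chloride 2. The arene 14 is the silyl ether of phenol 13, and 24 is made from acid 22 by way of 23.

## Alternatives that were turned down

**Alternative 1:** The textbook route cuts C1–C2 and C4–C5, an Effenberger α,α′-annulation. Forward, silyl enol ether A1 (C1 prenyl, C8 gem-dimethyl and C7 prenyl already in place) is condensed with malonyl dichloride to the bicyclic trione A2. O-methylation, bridgehead geranylation at C5, C3 aroylation and deprotection would follow. It was turned down for three reasons: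
- The annulation must C-acylate a fully substituted enol ether carbon next to the quaternary C8, so O-acylation and pyrandione formation compete strongly.
- The C7 stereocentre of A1 needs its own asymmetric alkylation and then controls the bridgeheads only through a modest thermodynamic preference.
- O-methylation of A2 gives two regioisomeric enol ethers.

The ring system, the stereocentres and the substituents each cost separate steps, and the sequence is no shorter than the one chosen.

**Alternative 2:** C5–C6 and C1–C8 are cut on the complete acylphloroglucinol. Forward, benzophenone A3 (geranyl and prenyl on the two free ring carbons) is dearomatised by alkylation with a lavandulyl-type electrophile to triketone A4, which is cyclised in acid. It was turned down for these reasons: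
- The geranyl- and prenyl-bearing carbons of A3 are electronically identical and sterically nearly so; alkylation would occur at both.
- In A4 the new quaternary centre C5 is a stereocentre because C1 and C3 differ. It forms without control from the remote C7, so each regioisomer is a pair of epimers and only one compound in four has the right constitution and configuration.
- The wrong C5 epimer can cyclise only through an axial-prenyl chair or through the acyl-bearing carbon, which gives the 7-epi or the type A skeleton.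

**Alternative 3:** C1–C8 is cut as an iodonium-induced carbocyclisation, and the C7 prenyl group is added afterwards. Forward, the achiral dienone A5 (geranyl and prenyl on C5) is treated with iodine to give iodide A6; radical allylation at C7, olefin cross-metathesis and the bridgehead chemistry follow. It was turned down for these reasons:
- The iodonium ion cannot tell the prenyl olefin from the geranyl 2,3-olefin; both are trisubstituted and sit at the same distance from the enol ether, so two skeletons would form.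
- Substrate and reagent are achiral, so A6 is racemic and a resolution is needed.
- The C7 side chain needs two further steps, one of them a metathesis in the presence of the geranyl chain.

Key step: step 9

## Route

**Step 1**
Reactants: 1 (4S)-4-benzyl-1,3-oxazolidin-2-one; 2 3-methylbut-2-enoyl chloride
Product: 4 (4S)-4-benzyl-3-(3-methylbut-2-enoyl)-1,3-oxazolidin-2-one, via lithium oxazolidinide 3 (not isolated)
Conditions: n-BuLi, THF, −78 °C; then 2, −78 to 0 °C
Reagents that add atoms: none
Why: N-acylation of the lithiated oxazolidinone by the acid chloride; no stereocentre is touched and no amine base is present that could deconjugate the enoyl group.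

**Step 2**
Reactants: 4 (4S)-4-benzyl-3-(3-methylbut-2-enoyl)-1,3-oxazolidin-2-one; 5 1-bromo-3-methylbut-2-ene (prenyl bromide)
Product: 7 (4S)-4-benzyl-3-[(2S)-5-methyl-2-(prop-1-en-2-yl)hex-4-enoyl]-1,3-oxazolidin-2-one, via sodium dienolate 6 (not isolated)
Conditions: NaN(SiMe3)2, THF, −78 °C; then 5, −78 to −40 °C
Reagents that add atoms: none
Why: Evans alkylation in its deconjugative form: γ-deprotonation gives the chelated Z-dienolate, which reacts at the α-carbon on the face opposite to the benzyl group. This sets the future C7 (2S in 7) and leaves the isopropenyl group out of conjugation.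

**Step 3**
Reactants: 7 (4S)-4-benzyl-3-[(2S)-5-methyl-2-(prop-1-en-2-yl)hex-4-enoyl]-1,3-oxazolidin-2-one
Product: 8 (2S)-5-methyl-2-(prop-1-en-2-yl)hex-4-en-1-ol ((S)-lavandulol)
Conditions: LiBH4, MeOH (1 equiv), Et2O, 0 °C
Reagents that add atoms: none
Why: Reductive cleavage of the N-acyl oxazolidinone to the primary alcohol with recovery of auxiliary 1; the conditions are too mild to epimerise the allylic α-centre.

**Step 4**
Reactants: 8 (2S)-5-methyl-2-(prop-1-en-2-yl)hex-4-en-1-ol
Product: 10 (2R)-2-(2-hydroxypropan-2-yl)-5-methylhex-4-en-1-ol, via organomercurial 9 (not isolated)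
Conditions: Hg(OAc)2 (1.0 equiv), THF/H2O 1:1, 0 °C to rt; then 3 M NaOH, NaBH4, 0 °C
Reagents that add atoms: water, O
Why: Oxymercuration–demercuration; the 1,1-disubstituted isopropenyl olefin is mercurated faster than the trisubstituted prenyl olefin (as in the hydration of limonene to α-terpineol), and water adds at the tertiary carbon. The stereocentre is untouched; its descriptor changes to R only through the priority change.

**Step 5**
Reactants: 10 (2R)-2-(2-hydroxypropan-2-yl)-5-methylhex-4-en-1-ol
Product: 12 (3R)-2,2-dimethyl-3-(3-methylbut-2-en-1-yl)oxetane, via monotosylate 11 (not isolated)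
Conditions: n-BuLi (1 equiv), THF, 0 °C; TsCl (1 equiv); then n-BuLi (1 equiv), 0 to 60 °C
Reagents that add atoms: none
Why: One-pot oxetane synthesis from a 1,3-diol: selective sulfonylation of the primary alkoxide, then intramolecular Williamson etherification (4-exo-tet) by the tertiary lithium alkoxide, helped by the gem-dimethyl group. The lithium counter-ion disfavours the competing fragmentation.

**Step 6**
Reactants: 13 3,5-dimethoxyphenol
Product: 14 (3,5-dimethoxyphenoxy)tri(propan-2-yl)silane
Conditions: i-Pr3SiCl, imidazole, DMF, rt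
Reagents that add atoms: chlorotri(propan-2-yl)silane, CC(C)[Si](Cl)(C(C)C)C(C)C
Why: Standard silylation of the phenol; the bulky silyl ether is a poor directing group, which leaves the position between the two methoxy groups as the site of metalation in step 7.

**Step 7**
Reactants: 14 (3,5-dimethoxyphenoxy)tri(propan-2-yl)silane; 12 (3R)-2,2-dimethyl-3-(3-methylbut-2-en-1-yl)oxetane
Product: 17 4-[(2R)-2-(2-hydroxypropan-2-yl)-5-methylhex-4-en-1-yl]-3,5-dimethoxyphenol, via aryllithium 15 (not isolated), via silyl ether alcohol 16 (not isolated)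
Conditions: n-BuLi, THF, 0 °C to rt; then 12, BF3·OEt2, −78 °C; aqueous work-up; then Bu4NF, THF, 0 °C
Reagents that add atoms: none
Why: Directed ortho-metalation between the two methoxy groups, then BF3-promoted SN2 opening of the oxetane at its unsubstituted CH2 carbon; this forms the aryl–C6 bond and releases the tertiary alcohol at C8. C7 is not involved; fluoride then frees the phenol.

**Step 8**
Reactants: 17 4-[(2R)-2-(2-hydroxypropan-2-yl)-5-methylhex-4-en-1-yl]-3,5-dimethoxyphenol; 18 (2E)-3,7-dimethylocta-2,6-dien-1-ol (geraniol)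
Product: 19 4-[(2E)-3,7-dimethylocta-2,6-dien-1-yl]-4-[(2R)-2-(2-hydroxypropan-2-yl)-5-methylhex-4-en-1-yl]-3,5-dimethoxycyclohexa-2,5-dien-1-one
Conditions: Pd(OAc)2 (5 mol %), PPh3 (20 mol %), Ti(OiPr)4 (25 mol %), 4 Å molecular sieves, toluene, 50 °C
Reagents that add atoms: none
Why: Tsuji–Trost-type dearomative C-allylation of a 4-alkyl-3,5-dimethoxyphenol with an allylic alcohol activated by the titanium alkoxide; the titanium aryloxide shields oxygen and the ortho carbons, so the π-geranyl complex is attacked by the electron-rich para carbon at its unsubstituted terminus. The new quaternary carbon (C5) is not a stereocentre because the dienone ring is symmetric.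

**Step 9**
Reactants: 19 4-[(2E)-3,7-dimethylocta-2,6-dien-1-yl]-4-[(2R)-2-(2-hydroxypropan-2-yl)-5-methylhex-4-en-1-yl]-3,5-dimethoxycyclohexa-2,5-dien-1-one
Product: 21 (1R,5S,7R)-5-[(2E)-3,7-dimethylocta-2,6-dien-1-yl]-4-methoxy-8,8-dimethyl-7-(3-methylbut-2-en-1-yl)bicyclo[3.3.1]non-3-ene-2,9-dione, via trichloroacetimidate 20 (not isolated)
Conditions: Cl3CCN, DBU (10 mol %), CH2Cl2, 0 °C; then Me3SiOTf (20 mol %), −78 to −40 °C; NaHCO3 quench
Reagents that add atoms: none
Why: DBU-catalysed addition of the tertiary alcohol to Cl3CCN gives imidate 20, whose nitrogen is the most basic site of the molecule, so a catalytic amount of Me3SiOTf at −78 °C ionises only the C8–O bond and leaves the dienone unprotonated. The tertiary C8 cation is trapped by C1, the α-carbon of one of the two vinylogous ester arms (C9(OMe)=C1H); the O-methyl oxocarbenium ion left at C9 passes its methyl group to the nitrogen of a further imidate, which releases C9=O and propagates the ionisation. The closest known reaction type is the cation-induced carbocyclisation of 4,4-disubstituted 3,5-dimethoxycyclohexa-2,5-dienones and of the related 1,5-dimethoxycyclohexa-1,4-dienes, in which a tertiary cationic centre attacks the enol ether carbon to form this same C1–C8 bond, combined with acid-catalysed SN1 alkylation by tertiary trichloroacetimidates. Ring B (C5–C6–C7–C8–C1–C9) closes in a 6-endo-trig mode with respect to the C1=C9 enol ether bond, through a chair in which C8 approaches C1 perpendicular to the dienone plane. C5 is prochiral in 19 and its two arms are diastereotopic: only closure onto the C9/C1 arm places the C7 prenyl group equatorial, whereas closure onto the other arm would force it axial and into the dienone ring, so the R centre at C7 should fix C5 as S and, because the bridgeheads are tied cis, C1 as R. The step needs (i) ionisation at C8 without protonation of the dienone or of the four trisubstituted olefins, secured by the imidate as the only strongly basic leaving group; (ii) C- rather than O-attack of the enol ether, the normal and irreversible course for enol ethers; (iii) preference of the vinylogous ester carbon over the geranyl 2,3-olefin, which could close a ring of the same size but is a much weaker π-nucleophile.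

**Step 10**
Reactants: 22 3,4-dihydroxybenzoic acid
Product: 23 tert-butyldimethylsilyl 3,4-bis[(tert-butyldimethylsilyl)oxy]benzoate
Conditions: t-BuMe2SiCl (3.3 equiv), imidazole, DMF, rt
Reagents that add atoms: tert-butyl(chloro)dimethylsilane, CC(C)(C)[Si](C)(C)Cl
Why: Exhaustive silylation of the two phenols and the acid; silyl ethers are the catechol protection that survives lithium amides and falls off under the final hydroxide treatment.

**Step 11**
Reactants: 23 tert-butyldimethylsilyl 3,4-bis[(tert-butyldimethylsilyl)oxy]benzoate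
Product: 24 3,4-bis[(tert-butyldimethylsilyl)oxy]benzoyl chloride
Conditions: (COCl)2, DMF (cat.), CH2Cl2, 0 °C to rt
Reagents that add atoms: oxalyl chloride, O=C(Cl)C(=O)Cl
Why: Direct conversion of a silyl ester into the acid chloride with the Vilsmeier reagent under neutral conditions; the aryl silyl ethers are not affected.

**Step 12**
Reactants: 21 (1R,5S,7R)-5-[(2E)-3,7-dimethylocta-2,6-dien-1-yl]-4-methoxy-8,8-dimethyl-7-(3-methylbut-2-en-1-yl)bicyclo[3.3.1]non-3-ene-2,9-dione; 24 3,4-bis[(tert-butyldimethylsilyl)oxy]benzoyl chloride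
Product: 26 (1S,5S,7R)-3-{3,4-bis[(tert-butyldimethylsilyl)oxy]benzoyl}-5-[(2E)-3,7-dimethylocta-2,6-dien-1-yl]-4-methoxy-8,8-dimethyl-7-(3-methylbut-2-en-1-yl)bicyclo[3.3.1]non-3-ene-2,9-dione, via vinyllithium 25 (not isolated)
Conditions: LiTMP (lithium 2,2,6,6-tetramethylpiperidide, 1.1 equiv), THF, −78 °C; then 24, −78 to −40 °C
Reagents that add atoms: none
Why: Kinetic α-lithiation of the β-methoxy enone at the vinylic C3–H, the most acidic proton of such bicyclic vinylogous esters, and acylation of the vinyllithium by the acid chloride. No stereocentre changes; the descriptor at C1 changes only through priorities.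

**Step 13**
Reactants: 26 (1S,5S,7R)-3-{3,4-bis[(tert-butyldimethylsilyl)oxy]benzoyl}-5-[(2E)-3,7-dimethylocta-2,6-dien-1-yl]-4-methoxy-8,8-dimethyl-7-(3-methylbut-2-en-1-yl)bicyclo[3.3.1]non-3-ene-2,9-dione; 5 1-bromo-3-methylbut-2-ene
Product: 28 (1S,5S,7R)-3-{3,4-bis[(tert-butyldimethylsilyl)oxy]benzoyl}-5-[(2E)-3,7-dimethylocta-2,6-dien-1-yl]-4-methoxy-8,8-dimethyl-1,7-bis(3-methylbut-2-en-1-yl)bicyclo[3.3.1]non-3-ene-2,9-dione, via bridgehead organolithium 27 (not isolated)
Conditions: LiTMP (1.3 equiv), THF, −78 °C; then 5 (excess), −78 to 0 °C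
Reagents that add atoms: none
Why: Bridgehead lithiation of the C1–H flanked by the C2 and C9 carbonyl groups (now the only acidic proton) and SN2 alkylation with the allylic bromide. The bicycle enforces retention at C1, and O-alkylation is excluded because it would create a bridgehead double bond.

**Step 14**
Reactants: 28 (1S,5S,7R)-3-{3,4-bis[(tert-butyldimethylsilyl)oxy]benzoyl}-5-[(2E)-3,7-dimethylocta-2,6-dien-1-yl]-4-methoxy-8,8-dimethyl-1,7-bis(3-methylbut-2-en-1-yl)bicyclo[3.3.1]non-3-ene-2,9-dione
Product: 29 (1S,5S,7R)-3-(3,4-dihydroxybenzoyl)-5-[(2E)-3,7-dimethylocta-2,6-dien-1-yl]-4-hydroxy-8,8-dimethyl-1,7-bis(3-methylbut-2-en-1-yl)bicyclo[3.3.1]non-3-ene-2,9-dione (CNP0160101.3)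
Conditions: LiOH·H2O (excess), 1,4-dioxane/H2O, degassed, argon, 90 °C; then 1 M HCl
Reagents that add atoms: lithium hydroxide, [Li+].[OH-]
Why: Saponification of the vinylogous methyl ester by addition–elimination of hydroxide at C4, with cleavage of both aryl silyl ethers in the same pot; exclusion of air protects the catecholate. No stereocentre is affected.

## Compound list

1 | (4S)-4-benzyl-1,3-oxazolidin-2-one | O=C1N[C@@H](Cc2ccccc2)CO1 | starting material
2 | 3-methylbut-2-enoyl chloride | CC(C)=CC(=O)Cl | starting material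
3 | lithium (4S)-4-benzyl-2-oxo-1,3-oxazolidin-3-ide | [Li]N1[C@@H](Cc2ccccc2)COC1=O | intermediate (not isolated)
4 | (4S)-4-benzyl-3-(3-methylbut-2-enoyl)-1,3-oxazolidin-2-one | CC(C)=CC(=O)N1[C@@H](Cc2ccccc2)COC1=O | intermediate
5 | 1-bromo-3-methylbut-2-ene | CC(C)=CCBr | starting material
6 | sodium (1Z)-1-[(4S)-4-benzyl-2-oxo-1,3-oxazolidin-3-yl]-3-methylbuta-1,3-dien-1-olate | [Na+].[O-]/C(=C\C(C)=C)N1[C@@H](Cc2ccccc2)COC1=O | intermediate (not isolated)
7 | (4S)-4-benzyl-3-[(2S)-5-methyl-2-(prop-1-en-2-yl)hex-4-enoyl]-1,3-oxazolidin-2-one | CC(C)=CC[C@@H](C(C)=C)C(=O)N1[C@@H](Cc2ccccc2)COC1=O | intermediate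
8 | (2S)-5-methyl-2-(prop-1-en-2-yl)hex-4-en-1-ol | CC(C)=CC[C@@H](C(C)=C)CO | intermediate
9 | acetoxy[(3R)-2-hydroxy-3-(hydroxymethyl)-2,6-dimethylhept-5-en-1-yl]mercury (both epimers at C2) | CC(C)=CC[C@H](CO)C(C)(O)C[Hg]OC(C)=O | intermediate (not isolated)
10 | (2R)-2-(2-hydroxypropan-2-yl)-5-methylhex-4-en-1-ol | CC(C)=CC[C@@H](C(C)(C)O)CO | intermediate
11 | (2R)-2-(2-hydroxypropan-2-yl)-5-methylhex-4-en-1-yl 4-methylbenzenesulfonate | CC(C)=CC[C@@H](C(C)(C)O)COS(=O)(=O)c1ccc(C)cc1 | intermediate (not isolated)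
12 | (3R)-2,2-dimethyl-3-(3-methylbut-2-en-1-yl)oxetane | CC(C)=CC[C@@H]1COC1(C)C | intermediate
13 | 3,5-dimethoxyphenol | COc1cc(O)cc(OC)c1 | starting material
14 | (3,5-dimethoxyphenoxy)tri(propan-2-yl)silane | COc1cc(O[Si](C(C)C)(C(C)C)C(C)C)cc(OC)c1 | intermediate
15 | {2,6-dimethoxy-4-[tri(propan-2-yl)silyloxy]phenyl}lithium | [Li]c1c(OC)cc(O[Si](C(C)C)(C(C)C)C(C)C)cc1OC | intermediate (not isolated)
16 | (3R)-3-({2,6-dimethoxy-4-[tri(propan-2-yl)silyloxy]phenyl}methyl)-2,6-dimethylhept-5-en-2-ol | CC(C)=CC[C@@H](C(C)(C)O)Cc1c(OC)cc(O[Si](C(C)C)(C(C)C)C(C)C)cc1OC | intermediate (not isolated)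
17 | 4-[(2R)-2-(2-hydroxypropan-2-yl)-5-methylhex-4-en-1-yl]-3,5-dimethoxyphenol | CC(C)=CC[C@@H](C(C)(C)O)Cc1c(OC)cc(O)cc1OC | intermediate
18 | (2E)-3,7-dimethylocta-2,6-dien-1-ol | CC(C)=CCC/C(C)=C/CO | starting material
19 | 4-[(2E)-3,7-dimethylocta-2,6-dien-1-yl]-4-[(2R)-2-(2-hydroxypropan-2-yl)-5-methylhex-4-en-1-yl]-3,5-dimethoxycyclohexa-2,5-dien-1-one | CC(C)=CCC/C(C)=C/CC1(C[C@@H](CC=C(C)C)C(C)(C)O)C(OC)=CC(=O)C=C1OC | intermediate
20 | (3R)-3-({1-[(2E)-3,7-dimethylocta-2,6-dien-1-yl]-2,6-dimethoxy-4-oxocyclohexa-2,5-dien-1-yl}methyl)-2,6-dimethylhept-5-en-2-yl 2,2,2-trichloroethanimidate | CC(C)=CCC/C(C)=C/CC1(C[C@@H](CC=C(C)C)C(C)(C)OC(=N)C(Cl)(Cl)Cl)C(OC)=CC(=O)C=C1OC | intermediate (not isolated)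
21 | (1R,5S,7R)-5-[(2E)-3,7-dimethylocta-2,6-dien-1-yl]-4-methoxy-8,8-dimethyl-7-(3-methylbut-2-en-1-yl)bicyclo[3.3.1]non-3-ene-2,9-dione | CC(C)=CCC/C(C)=C/C[C@]12C[C@@H](CC=C(C)C)C(C)(C)[C@H](C(=O)C=C1OC)C2=O | intermediate
22 | 3,4-dihydroxybenzoic acid | O=C(O)c1ccc(O)c(O)c1 | starting material
23 | tert-butyldimethylsilyl 3,4-bis[(tert-butyldimethylsilyl)oxy]benzoate | CC(C)(C)[Si](C)(C)OC(=O)c1ccc(O[Si](C)(C)C(C)(C)C)c(O[Si](C)(C)C(C)(C)C)c1 | intermediate
24 | 3,4-bis[(tert-butyldimethylsilyl)oxy]benzoyl chloride | O=C(Cl)c1ccc(O[Si](C)(C)C(C)(C)C)c(O[Si](C)(C)C(C)(C)C)c1 | intermediate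
25 | C3-lithio derivative of 21, (1R,5S,7R) | CC(C)=CCC/C(C)=C/C[C@]12C[C@@H](CC=C(C)C)C(C)(C)[C@H](C(=O)C([Li])=C1OC)C2=O | intermediate (not isolated)
26 | (1S,5S,7R)-3-{3,4-bis[(tert-butyldimethylsilyl)oxy]benzoyl}-5-[(2E)-3,7-dimethylocta-2,6-dien-1-yl]-4-methoxy-8,8-dimethyl-7-(3-methylbut-2-en-1-yl)bicyclo[3.3.1]non-3-ene-2,9-dione | CC(C)=CCC/C(C)=C/C[C@]12C[C@@H](CC=C(C)C)C(C)(C)[C@H](C(=O)C(C(=O)c3ccc(O[Si](C)(C)C(C)(C)C)c(O[Si](C)(C)C(C)(C)C)c3)=C1OC)C2=O | intermediate
27 | C1-lithio derivative of 26, (1S,5S,7R) | CC(C)=CCC/C(C)=C/C[C@]12C[C@@H](CC=C(C)C)C(C)(C)[C@]([Li])(C(=O)C(C(=O)c3ccc(O[Si](C)(C)C(C)(C)C)c(O[Si](C)(C)C(C)(C)C)c3)=C1OC)C2=O | intermediate (not isolated)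
28 | (1S,5S,7R)-3-{3,4-bis[(tert-butyldimethylsilyl)oxy]benzoyl}-5-[(2E)-3,7-dimethylocta-2,6-dien-1-yl]-4-methoxy-8,8-dimethyl-1,7-bis(3-methylbut-2-en-1-yl)bicyclo[3.3.1]non-3-ene-2,9-dione | CC(C)=CCC/C(C)=C/C[C@]12C[C@@H](CC=C(C)C)C(C)(C)[C@](CC=C(C)C)(C(=O)C(C(=O)c3ccc(O[Si](C)(C)C(C)(C)C)c(O[Si](C)(C)C(C)(C)C)c3)=C1OC)C2=O | intermediate
29 | (1S,5S,7R)-3-(3,4-dihydroxybenzoyl)-5-[(2E)-3,7-dimethylocta-2,6-dien-1-yl]-4-hydroxy-8,8-dimethyl-1,7-bis(3-methylbut-2-en-1-yl)bicyclo[3.3.1]non-3-ene-2,9-dione | CC(C)=CCC/C(C)=C/C[C@]12C[C@@H](CC=C(C)C)C(C)(C)[C@](CC=C(C)C)(C(=O)C(C(=O)c3ccc(O)c(O)c3)=C1O)C2=O | target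

## Step count and risk

Total step count: 14. Longest linear sequence: 11 steps (steps 1–5, 7, 8, 9, 12, 13, 14); steps 6 and 10–11 are side branches.

**Step 9 (key step).** The α-carbon of a vinylogous ester is only a moderate π-nucleophile and has to bond to a fully substituted carbon. The tertiary cation may therefore escape by loss of a proton to the isopropenyl or isopropylidene olefins, which is irreversible in the buffered medium. Other exits are collapse with its counter-ion to the N-tert-alkyl trichloroacetamide and capture by the enol ether oxygen. Capture by oxygen would later give the demethylated trione of the same skeleton. If free acid accumulates, the O-protonated dienone may also lose the geranyl group by heterolysis and revert to phenol 17.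

The fallback changes the nucleophile and the medium; it sets out from 19 and returns at 21. Both enol ethers of 19 would be hydrolysed (LiOH, aqueous dioxane) to 2-[(2E)-3,7-dimethylocta-2,6-dien-1-yl]-2-[(2R)-2-(2-hydroxypropan-2-yl)-5-methylhex-4-en-1-yl]cyclohexane-1,3,5-trione F1. This acidic, non-basic triketone belongs to the substrate class for which cyclisation of a tertiary cation onto a dearomatised phloroglucinol enol in formic acid is established. In formic acid at room temperature F1 should close under the same chair control to (1R,5S,7R)-5-[(2E)-3,7-dimethylocta-2,6-dien-1-yl]-8,8-dimethyl-7-(3-methylbut-2-en-1-yl)bicyclo[3.3.1]nonane-2,4,9-trione F2. O-Methylation (Me3SiCHN2, MeOH/toluene) would give 21 together with its regioisomer (1S,5R,7R)-1-[(2E)-3,7-dimethylocta-2,6-dien-1-yl]-4-methoxy-6,6-dimethyl-7-(3-methylbut-2-en-1-yl)bicyclo[3.3.1]non-3-ene-2,9-dione F3, which is separated and recycled to F2 by hydrolysis.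

**Step 8.** Site selectivity may be poor: the π-geranyl complex can be attacked through oxygen or through the two free ortho carbons instead of the substituted para carbon, and syn–anti isomerisation of the complex can erode the E geometry.

The fallback builds the quaternary carbon by anionic alkylation of a Birch-derived diene; it sets out from 12 and returns at 19. 2-Lithio-1,3-dimethoxybenzene (from 1,3-dimethoxybenzene and n-BuLi) would open 12 with BF3·OEt2 to (3R)-3-[(2,6-dimethoxyphenyl)methyl]-2,6-dimethylhept-5-en-2-ol F4. Birch reduction (Li, NH3, t-BuOH, THF, −78 °C) would give (3R)-3-[(2,6-dimethoxycyclohexa-2,5-dien-1-yl)methyl]-2,6-dimethylhept-5-en-2-ol F5. Double deprotonation (t-BuLi, 2 equiv) and alkylation of the carbon between the two enol ethers with geranyl bromide would give (3R)-3-({1-[(2E)-3,7-dimethylocta-2,6-dien-1-yl]-2,6-dimethoxycyclohexa-2,5-dien-1-yl}methyl)-2,6-dimethylhept-5-en-2-ol F6. Allylic oxidation of the doubly activated ring CH2 (t-BuOOH, Pd(OH)2/C, K2CO3, CH2Cl2) would then lead to 19.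

**Step 13.** The bridgehead carbanion at C1 is flanked by the quaternary C8, so the SN2 step with prenyl bromide may be too slow, and the anion may be reprotonated on work-up or decompose on warming.

The fallback replaces the polar alkylation by a radical one; it sets out from 26 and returns at 28. The same lithiation quenched with iodine should give the bridgehead iodide (1R,5S,7R)-3-{3,4-bis[(tert-butyldimethylsilyl)oxy]benzoyl}-5-[(2E)-3,7-dimethylocta-2,6-dien-1-yl]-1-iodo-4-methoxy-8,8-dimethyl-7-(3-methylbut-2-en-1-yl)bicyclo[3.3.1]non-3-ene-2,9-dione F7. Keck allylation (allyltributylstannane, AIBN, toluene, 80 °C) would give the C1-allyl compound (1S,5S,7R)-3-{3,4-bis[(tert-butyldimethylsilyl)oxy]benzoyl}-5-[(2E)-3,7-dimethylocta-2,6-dien-1-yl]-4-methoxy-8,8-dimethyl-7-(3-methylbut-2-en-1-yl)-1-(prop-2-en-1-yl)bicyclo[3.3.1]non-3-ene-2,9-dione F8. Cross-metathesis with 2-methylbut-2-ene (second-generation Hoveyda–Grubbs catalyst, short reaction time to spare the geranyl olefins) would convert the allyl group into prenyl and give 28.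

**Step 12.** Proton transfer from the bridgehead C1–H to the vinyllithium, or direct competing metalation at C1, may lead to acylation at C1 or to mixtures.

The fallback inverts the order of the two substitutions with a blocking group; it sets out from 21 and returns at 28. LiTMP with Me3SiCl present in situ would give the C3-silyl compound (1S,5S,7R)-5-[(2E)-3,7-dimethylocta-2,6-dien-1-yl]-4-methoxy-8,8-dimethyl-7-(3-methylbut-2-en-1-yl)-3-(trimethylsilyl)bicyclo[3.3.1]non-3-ene-2,9-dione F9. Bridgehead lithiation and reaction with 5 would give (1S,5S,7R)-5-[(2E)-3,7-dimethylocta-2,6-dien-1-yl]-4-methoxy-8,8-dimethyl-1,7-bis(3-methylbut-2-en-1-yl)-3-(trimethylsilyl)bicyclo[3.3.1]non-3-ene-2,9-dione F10. Bu4NF would remove the silyl group to give (1R,5S,7R)-5-[(2E)-3,7-dimethylocta-2,6-dien-1-yl]-4-methoxy-8,8-dimethyl-1,7-bis(3-methylbut-2-en-1-yl)bicyclo[3.3.1]non-3-ene-2,9-dione F11. C3-lithiation of F11 and acylation with 24 would then give 28.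

## Further compounds

F1 | step 9 | 2-[(2E)-3,7-dimethylocta-2,6-dien-1-yl]-2-[(2R)-2-(2-hydroxypropan-2-yl)-5-methylhex-4-en-1-yl]cyclohexane-1,3,5-trione | CC(C)=CCC/C(C)=C/CC1(C[C@@H](CC=C(C)C)C(C)(C)O)C(=O)CC(=O)CC1=O
F2 | step 9 | (1R,5S,7R)-5-[(2E)-3,7-dimethylocta-2,6-dien-1-yl]-8,8-dimethyl-7-(3-methylbut-2-en-1-yl)bicyclo[3.3.1]nonane-2,4,9-trione | CC(C)=CCC/C(C)=C/C[C@]12C[C@@H](CC=C(C)C)C(C)(C)[C@H](C(=O)CC1=O)C2=O
F3 | step 9 | (1S,5R,7R)-1-[(2E)-3,7-dimethylocta-2,6-dien-1-yl]-4-methoxy-6,6-dimethyl-7-(3-methylbut-2-en-1-yl)bicyclo[3.3.1]non-3-ene-2,9-dione | CC(C)=CCC/C(C)=C/C[C@]12C[C@@H](CC=C(C)C)C(C)(C)[C@H](C(OC)=CC1=O)C2=O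
F4 | step 8 | (3R)-3-[(2,6-dimethoxyphenyl)methyl]-2,6-dimethylhept-5-en-2-ol | CC(C)=CC[C@@H](C(C)(C)O)Cc1c(OC)cccc1OC
F5 | step 8 | (3R)-3-[(2,6-dimethoxycyclohexa-2,5-dien-1-yl)methyl]-2,6-dimethylhept-5-en-2-ol | CC(C)=CC[C@@H](C(C)(C)O)CC1C(OC)=CCC=C1OC
F6 | step 8 | (3R)-3-({1-[(2E)-3,7-dimethylocta-2,6-dien-1-yl]-2,6-dimethoxycyclohexa-2,5-dien-1-yl}methyl)-2,6-dimethylhept-5-en-2-ol | CC(C)=CCC/C(C)=C/CC1(C[C@@H](CC=C(C)C)C(C)(C)O)C(OC)=CCC=C1OC
F7 | step 13 | (1R,5S,7R)-3-{3,4-bis[(tert-butyldimethylsilyl)oxy]benzoyl}-5-[(2E)-3,7-dimethylocta-2,6-dien-1-yl]-1-iodo-4-methoxy-8,8-dimethyl-7-(3-methylbut-2-en-1-yl)bicyclo[3.3.1]non-3-ene-2,9-dione | CC(C)=CCC/C(C)=C/C[C@]12C[C@@H](CC=C(C)C)C(C)(C)[C@](I)(C(=O)C(C(=O)c3ccc(O[Si](C)(C)C(C)(C)C)c(O[Si](C)(C)C(C)(C)C)c3)=C1OC)C2=O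
F8 | step 13 | (1S,5S,7R)-3-{3,4-bis[(tert-butyldimethylsilyl)oxy]benzoyl}-5-[(2E)-3,7-dimethylocta-2,6-dien-1-yl]-4-methoxy-8,8-dimethyl-7-(3-methylbut-2-en-1-yl)-1-(prop-2-en-1-yl)bicyclo[3.3.1]non-3-ene-2,9-dione | CC(C)=CCC/C(C)=C/C[C@]12C[C@@H](CC=C(C)C)C(C)(C)[C@](CC=C)(C(=O)C(C(=O)c3ccc(O[Si](C)(C)C(C)(C)C)c(O[Si](C)(C)C(C)(C)C)c3)=C1OC)C2=O
F9 | step 12 | (1S,5S,7R)-5-[(2E)-3,7-dimethylocta-2,6-dien-1-yl]-4-methoxy-8,8-dimethyl-7-(3-methylbut-2-en-1-yl)-3-(trimethylsilyl)bicyclo[3.3.1]non-3-ene-2,9-dione | CC(C)=CCC/C(C)=C/C[C@]12C[C@@H](CC=C(C)C)C(C)(C)[C@H](C(=O)C([Si](C)(C)C)=C1OC)C2=O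
F10 | step 12 | (1S,5S,7R)-5-[(2E)-3,7-dimethylocta-2,6-dien-1-yl]-4-methoxy-8,8-dimethyl-1,7-bis(3-methylbut-2-en-1-yl)-3-(trimethylsilyl)bicyclo[3.3.1]non-3-ene-2,9-dione | CC(C)=CCC/C(C)=C/C[C@]12C[C@@H](CC=C(C)C)C(C)(C)[C@](CC=C(C)C)(C(=O)C([Si](C)(C)C)=C1OC)C2=O
F11 | step 12 | (1R,5S,7R)-5-[(2E)-3,7-dimethylocta-2,6-dien-1-yl]-4-methoxy-8,8-dimethyl-1,7-bis(3-methylbut-2-en-1-yl)bicyclo[3.3.1]non-3-ene-2,9-dione | CC(C)=CCC/C(C)=C/C[C@]12C[C@@H](CC=C(C)C)C(C)(C)[C@](CC=C(C)C)(C(=O)C=C1OC)C2=O
A1 | alternative 1 | {[(4S)-3,3-dimethyl-2,4-bis(3-methylbut-2-en-1-yl)cyclohex-1-en-1-yl]oxy}trimethylsilane | C[Si](C)(C)OC1=C(CC=C(C)C)C(C)(C)[C@H](CC=C(C)C)CC1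
A2 | alternative 1 | (1R,5S,7R)-4-hydroxy-8,8-dimethyl-1,7-bis(3-methylbut-2-en-1-yl)bicyclo[3.3.1]non-3-ene-2,9-dione | [C@H]12C[C@@H](CC=C(C)C)C(C)(C)[C@](CC=C(C)C)(C(=O)C=C1O)C2=O
A3 | alternative 2 | {3,4-bis[(tert-butyldimethylsilyl)oxy]phenyl}{3-[(2E)-3,7-dimethylocta-2,6-dien-1-yl]-2,4,6-trihydroxy-5-(3-methylbut-2-en-1-yl)phenyl}methanone | CC(C)=CCC/C(C)=C/Cc1c(O)c(CC=C(C)C)c(O)c(C(=O)c2ccc(O[Si](C)(C)C(C)(C)C)c(O[Si](C)(C)C(C)(C)C)c2)c1O
A4 | alternative 2 | 2-{3,4-bis[(tert-butyldimethylsilyl)oxy]benzoyl}-6-[(2E)-3,7-dimethylocta-2,6-dien-1-yl]-3,5-dihydroxy-6-[(2R)-2-(2-hydroxypropan-2-yl)-5-methylhex-4-en-1-yl]-4-(3-methylbut-2-en-1-yl)cyclohexa-2,4-dien-1-one (both epimers at C6) | CC(C)=CCC/C(C)=C/CC1(C[C@@H](CC=C(C)C)C(C)(C)O)C(=O)C(C(=O)c2ccc(O[Si](C)(C)C(C)(C)C)c(O[Si](C)(C)C(C)(C)C)c2)=C(O)C(CC=C(C)C)=C1O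
A5 | alternative 3 | 4-[(2E)-3,7-dimethylocta-2,6-dien-1-yl]-3,5-dimethoxy-4-(3-methylbut-2-en-1-yl)cyclohexa-2,5-dien-1-one | CC(C)=CCC/C(C)=C/CC1(CC=C(C)C)C(OC)=CC(=O)C=C1OC
A6 | alternative 3 | rac-5-[(2E)-3,7-dimethylocta-2,6-dien-1-yl]-7-iodo-4-methoxy-8,8-dimethylbicyclo[3.3.1]non-3-ene-2,9-dione (racemate) | CC(C)=CCC/C(C)=C/CC12CC(I)C(C)(C)C(C(=O)C=C1OC)C2=O
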